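**Retrosynthetic overview**

- Sacidumlignan A is read as two 2,6-dimethoxyphenol nuclei plus a 2,3-dimethyl four-carbon chain. C1 of ring B carries two para-phenol carbons (C1' of the pendant ring and C8a of ring A), and C4 is bonded to C4a, the ring A carbon ortho to the C5 methoxy group.
- Cutting C1–C1', C1–C8a and C4–C4a in one operation gives two molecules of 2,6-dimethoxyphenol and (Z)-2,3-dimethylbut-2-enedial, used as its cyclic bis(methyl acetal), 2,5-dimethoxy-3,4-dimethyl-2,5-dihydrofuran.
- The bis-acetal comes from 3,4-dimethylfuran (bromine in methanol), the furan from 3,4-dimethylfuran-2(5H)-one (i-Bu2AlH), and the butenolide from 2,3-dimethylmaleic anhydride (NaBH4).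
- Ring order: ring A and the pendant ring are bought as the phenol; ring B is the only ring made, formed last and aromatised by loss of water, with no oxidant and no protecting group.

Key step: step 4

Remark: atom labels are those of the target naphthalene (C1 aryl-bearing, C2 and C3 methyl-bearing, C4 the free CH, C5 and C7 methoxy, C6 hydroxy); the bis-acetal is used as its cis/trans mixture because both acetal centres are destroyed.

Step 1
Reactants: 1 2,3-dimethylmaleic anhydride
Product: 2 3,4-dimethylfuran-2(5H)-one
Conditions: NaBH4, THF, 0 °C to rt; then aq HCl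
Reagents that add atoms: none
Why: Chemoselective anhydride-to-lactone reduction, in which NaBH4 takes one carbonyl of the symmetric anhydride down to the hydroxy carboxylate, which resists further hydride and lactonises on acidification.

Step 2
Reactants: 2 3,4-dimethylfuran-2(5H)-one
Product: 4 3,4-dimethylfuran, via lactol 3 (not isolated)
Conditions: i-Bu2AlH (1.1 equiv), Et2O, −78 °C; then 2 M aq HCl, 0 °C to rt
Reagents that add atoms: none
Why: Butenolide-to-furan reduction–dehydration, in which partial reduction with i-Bu2AlH stops at the aluminium lactolate at low temperature and the freed lactol loses water in the acidic quench because the product is an aromatic furan.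

Step 3
Reactants: 4 3,4-dimethylfuran
Product: 5 2,5-dimethoxy-3,4-dimethyl-2,5-dihydrofuran (cis/trans mixture)
Conditions: Br2 (1.0 equiv), Na2CO3 (2.2 equiv), MeOH, −40 °C
Reagents that add atoms: methanol, SMILES CO
Why: Clauson-Kaas oxidative methoxylation, in which bromine adds across the two alpha carbons of the furan and methanol replaces both bromides through oxocarbenium ions while the carbonate buffer protects the acid-labile bis-acetal.

Step 4
Reactants: 5 2,5-dimethoxy-3,4-dimethyl-2,5-dihydrofuran; 6 2,6-dimethoxyphenol
Product: 10 sacidumlignan A, via monoaryl dihydrofuran acetal 7 (not isolated), via diaryl enal 8 (not isolated), via dihydronaphthalenol 9 (not isolated)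
Conditions: 6 (4 equiv), CF3SO3H (20 mol %), (CF3)2CHOH, 0 °C, slow addition of 5; then 50 °C
Reagents that add atoms: none
Why: Proposed new method: CF3SO3H ionises one acetal carbon of 5 to an allylic oxocarbenium ion that the para carbon of 6 attacks to give 7 (bond C1–C1'), the para-hydroxybenzylic and allylic ring C–O bond of 7 then ionises to a quinone-methide-like cation that a second molecule of 6 captures through its para carbon (bond C1–C8a) to give enal 8, and the protonated aldehyde carbon C4 attacks C4a, which is ortho to one methoxy group and para to the other, to give 9. Ring B is thus closed by a 6-exo-trig Friedel–Crafts hydroxyalkylation, which requires the Z-enal that the dihydrofuran delivers and that the dienol of 8 can restore, and 1,4-loss of water across C4–OH and C1–H then makes ring B aromatic without an oxidant. The closest known reaction types are the bisphenol-type double arylation of aldehydes by phenols, the acid-catalysed benzannulation of indoles with 2,5-dimethoxytetrahydrofuran to carbazoles, and the Bradsher cyclodehydration. No stereocenter remains, because C1 and C4 of 9 both become sp2. The step needs chemoselectivity for double arylation at C1 ahead of ring closure and ahead of loss of methanol from 7 with aromatisation to a 2-arylfuran; these diversions are unimolecular whereas the wanted captures are bimolecular in 6, so slow addition of 5 to an excess of 6 in an ionising, weakly nucleophilic solvent should favour 8, helped by the strongly stabilised para-hydroxybenzyl cation. Regiochemistry rests on the usual para reactivity of 6 and on the identity of the two aryl groups, which makes closure onto either ring give the same product.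

**Compound list**

1 | 2,3-dimethylmaleic anhydride | CC1=C(C)C(=O)OC1=O | starting material
2 | 3,4-dimethylfuran-2(5H)-one | CC1=C(C)C(=O)OC1 | intermediate
3 | 3,4-dimethyl-2,5-dihydrofuran-2-ol (lactol, not isolated) | CC1=C(C)C(O)OC1 | intermediate
4 | 3,4-dimethylfuran | Cc1cocc1C | intermediate
5 | 2,5-dimethoxy-3,4-dimethyl-2,5-dihydrofuran (cis/trans mixture) | COC1OC(OC)C(C)=C1C | intermediate
6 | 2,6-dimethoxyphenol | COc1cccc(OC)c1O | starting material
7 | 2,6-dimethoxy-4-(5-methoxy-3,4-dimethyl-2,5-dihydrofuran-2-yl)phenol (diastereomer mixture, not isolated) | COC1OC(c2cc(OC)c(O)c(OC)c2)C(C)=C1C | intermediate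
8 | (Z)-4,4-bis(4-hydroxy-3,5-dimethoxyphenyl)-2,3-dimethylbut-2-enal (not isolated) | O=C/C(C)=C(/C)C(c1cc(OC)c(O)c(OC)c1)c1cc(OC)c(O)c(OC)c1 | intermediate
9 | 4-(4-hydroxy-3,5-dimethoxyphenyl)-6,8-dimethoxy-2,3-dimethyl-1,4-dihydronaphthalene-1,7-diol (diastereomer mixture, not isolated) | COc1cc(C2C(C)=C(C)C(O)c3c(OC)c(O)c(OC)cc23)cc(OC)c1O | intermediate
10 | sacidumlignan A, 5-(4-hydroxy-3,5-dimethoxyphenyl)-1,3-dimethoxy-6,7-dimethylnaphthalen-2-ol | COc1cc(-c2c(C)c(C)cc3c(OC)c(O)c(OC)cc23)cc(OC)c1O | target

**Step count**

Total step count: 4. Longest linear sequence: 4 steps (1 → 2 → 4 → 5 → 10; phenol 6 enters at step 4).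

**Steps most likely to fail**

1. Step 4 (proposed new method). Several processes could stop the three-bond cascade from converging:
- Mono-adduct 7 may ionise at its remaining acetal carbon instead of at the benzylic C–O bond, and then either lose a proton with aromatisation to a furan or accept the second phenol at C4 instead of C1.
- The ring may close after a single arylation.
- A third phenol may attack the aldehyde of 8 before ring closure.
- The phenol may react through a carbon ortho to a methoxy group.

Fallback (known chemistry only), setting out from 6 and 2 and returning at 10. Phenol 6 would be brominated para to the hydroxyl group (NBS, CHCl3, −40 °C) to 4-bromo-2,6-dimethoxyphenol F1 and benzylated (BnBr, K2CO3, DMF) to 2-(benzyloxy)-5-bromo-1,3-dimethoxybenzene F2. Butenolide 2 would be hydrogenated (H2, Rh/Al2O3, EtOAc) to racemic cis-3,4-dimethyldihydrofuran-2(3H)-one F3. Bromine–lithium exchange on F2 (n-BuLi, THF, −78 °C) and double addition of the aryllithium to the lactone carbonyl of F3 should give 1,1-bis[4-(benzyloxy)-3,5-dimethoxyphenyl]-2,3-dimethylbutane-1,4-diol F4. Swern oxidation of its primary alcohol ((COCl)2, DMSO, Et3N, CH2Cl2, −78 °C) should give the hydroxy aldehyde, which closes to 5,5-bis[4-(benzyloxy)-3,5-dimethoxyphenyl]-3,4-dimethyltetrahydrofuran-2-ol F5. Treatment with p-TsOH in toluene should bring about the established cyclodehydration of a γ-aryl-γ-hydroxy aldehyde: Friedel–Crafts attack of the aldehyde carbon on the ortho carbon of one aryl group and loss of two molecules of water, giving O,O'-dibenzyl sacidumlignan A F6. The methyl-bearing stereocenters are lost in this aromatisation. Hydrogenolysis (H2, Pd/C, EtOAc–MeOH) then returns to 10.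

2. Step 2. The lactolate may be reduced further to the diol if the temperature rises, the furan may oligomerise in the acidic quench, and the low-boiling furan may be lost on concentration.

Fallback, setting out from 1 and returning at 5 without passing through the furan. Anhydride 1 would be reduced completely (LiAlH4, THF, 0 °C to reflux) to (Z)-2,3-dimethylbut-2-ene-1,4-diol F7. A double Swern oxidation, with both hydroxyl groups activated before Et3N is added so that no lactol can intervene, should give (Z)-2,3-dimethylbut-2-enedial F8. In methanol with PPTS this should close to the cyclic bis-acetal 5.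

3. Step 3. Bromine and methanol may add to the tetrasubstituted C3=C4 bond of the product, and the bis-acetal may ring-open or decompose under acid once the buffer is exhausted.

Fallback, setting out from 4 and returning at 5 without a halogen. Furan 4 would be photooxygenated in methanol–CH2Cl2 (O2, tetraphenylporphyrin, visible light, −78 °C); [4+2] addition of singlet oxygen and methanolysis of the endoperoxide should give 2-hydroperoxy-5-methoxy-3,4-dimethyl-2,5-dihydrofuran F9. Reduction with Me2S at low temperature should give 5-methoxy-3,4-dimethyl-2,5-dihydrofuran-2-ol F10, which is converted into 5 with MeOH and PPTS.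

**Further compounds**

F1 | step 4 | 4-bromo-2,6-dimethoxyphenol | COc1cc(Br)cc(OC)c1O
F2 | step 4 | 2-(benzyloxy)-5-bromo-1,3-dimethoxybenzene | COc1cc(Br)cc(OC)c1OCc1ccccc1
F3 | step 4 | cis-3,4-dimethyldihydrofuran-2(3H)-one (racemic, one enantiomer drawn) | C[C@H]1COC(=O)[C@H]1C
F4 | step 4 | 1,1-bis[4-(benzyloxy)-3,5-dimethoxyphenyl]-2,3-dimethylbutane-1,4-diol (racemic, relative configuration of F3) | OC[C@H](C)[C@H](C)C(O)(c1cc(OC)c(OCc2ccccc2)c(OC)c1)c1cc(OC)c(OCc2ccccc2)c(OC)c1
F5 | step 4 | 5,5-bis[4-(benzyloxy)-3,5-dimethoxyphenyl]-3,4-dimethyltetrahydrofuran-2-ol (racemic, anomer mixture) | OC1[C@H](C)[C@H](C)C(c2cc(OC)c(OCc3ccccc3)c(OC)c2)(c2cc(OC)c(OCc3ccccc3)c(OC)c2)O1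
F6 | step 4 | O,O'-dibenzyl sacidumlignan A | COc1cc(-c2c(C)c(C)cc3c(OC)c(OCc4ccccc4)c(OC)cc23)cc(OC)c1OCc1ccccc1
F7 | step 2 | (Z)-2,3-dimethylbut-2-ene-1,4-diol | OC/C(C)=C(/C)CO
F8 | step 2 | (Z)-2,3-dimethylbut-2-enedial | O=C/C(C)=C(/C)C=O
F9 | step 3 | 2-hydroperoxy-5-methoxy-3,4-dimethyl-2,5-dihydrofuran | COC1OC(OO)C(C)=C1C
F10 | step 3 | 5-methoxy-3,4-dimethyl-2,5-dihydrofuran-2-ol | COC1OC(O)C(C)=C1C
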